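At the reading time of 1.0 h, each molecule of D in these flasks has met a fork: it has gone to the ring Z or to something unseen, or it is still waiting.

| flask | D | remark | time |
|---|---|---|---|
| Friday's | 0.44 M | run made earlier |  |
| west | 0.40 M |  | 1.0 h |
| south-east | 0.50 M |  | 1.0 h |
| north-west | 0.80 M |  | 1.0 h |

Friday's run (percent of the D charged)

| time / min | Z / % | D / % |
|---|---|---|
| 0.667 | 1.2 | 97.4 |
| 2.00 | 4.6 | 92.8 |
| 3.00 | 5.4 | 90.1 |
| 5.00 | 9.7 | 83.5 |
| 8.00 | 11.9 | 76.0 |
| 10.0 | 15.7 | 70.7 |
| 12.0 | 16.6 | 66.1 |

(each reading ± 0.5 percentage points)

- what was read earlier has a scatter of 0.5 percentage points, one standard deviation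
- a reading or a percentage of Z counts all its forms, free or not
- the concentration of Z that is asked is that of its free form alone
- "hardly changes" means that all values lie within two and a half points (for a concentration: within two and a half percent of the largest)

- [Z] (only what is free in solution) at the end for west, south-east, north-west, in this order
- how the row runs (falls, then rises / falls all the way / hardly changes / rises, then falls / rises all the way)

At its last reading Friday's run holds Z at 16.6% and D at 66.1%, so the fraction of lost D found as Z is 0.490, and this Z share, a selectivity, is the quantity to carry. Continued as a plain decay, D keeps 12.6% of its charge at the reading. In the first extreme the side route is first order like the Z route, so the fork ignores the charge and each flask holds 0.428 of its charge as Z. In the second extreme the side route needs two D to meet, so the odds for Z, 0.960 on Friday's charge of 0.44 M, shrink as the charge grows, and Z becomes 0.449 of the charge in west but 0.302 in north-west. One charge cannot separate these extremes, so the real flasks should lie near or between them. Taking Z as free, this reckoning commits to a rising row, because north-west's charge exceeds west's by more than its fraction falls, with west near 0.171 M and north-west near 0.241 M.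

The forecast reads 0.17 M, 0.21 M and 0.33 M, a row that rises all the way, higher than this reckoning at north-west, on the ground that “first-order behaviour makes this independent of concentration”.

The flasks give 0.154 M, 0.182 M and 0.254 M, a row that rises all the way.

    Z → G (k = 0.00887 min⁻¹)
    D → Z (k = 0.0192 min⁻¹)
    2 D → L (k = 0.0217 L mol⁻¹ min⁻¹)
    J ⇌ Z, rate k4*(cs4 - [Z]) while solid is left; crystals form when [Z] > cs4 (solubility = 0.570 M, k = 0.410 min⁻¹)

In west, D turned into Z and pairs of D turned into L side by side, and at 0.500 h D stood at 40.3%, Z at 31.7% and L at 22.8%, a Z share of 0.531; Z went on turning into G, which rose from 5.14% to 14.8% by 1.00 h, when the Z share in west stood at 0.478. North-west ran the same steps and held 41.4% as L at 1.00 h, with a Z share of 0.370.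

(Readings and results were computed with made-up constants; the scatter is artificial.)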